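## Structural features

- The target is a flavonol: a 4H-chromen-4-one (benzo ring A fused to pyranone ring C) that carries a 1,3,4-trisubstituted phenyl ring B at C2 and oxygen at C3, C5, C7, C3' and C4'.
- There is no stereocentre. The problem is connectivity and the distinction of five hydroxyl groups: O3, O7 and O4' are hydrogen sulfate esters, while O5 and O3' stay free.
- The aryl and enol sulfate monoesters are the fragile groups. As salts they tolerate base and hydrogenolysis, but acid cleaves them, so they must come last and any later deprotection must be neutral.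
- O5 is chelated to the C4 carbonyl and is the least nucleophilic hydroxyl, so it needs no protection against sulfation. O3' and O4' are neighbours of similar acidity, so their distinction is the real selectivity problem and has to be built into the ring B building block.
- Ring C is the only ring that has to be made. Its carbonyl carbon C4 is bonded to C4a, which lies between C8a (bearing O1) and C5 (bearing O5) on a phloroglucinol-type ring A.
- Feature exploited: a 3,5-dioxygenated phenoxy group is locally C2-symmetric. Its two ortho carbons are identical and are the most nucleophilic arene positions in the molecule, so ring C can be closed at the C4–C4a carbon–carbon bond with no regiochemical question.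
- In one sentence: ring C is closed by intramolecular Friedel–Crafts acylation at C4–C4a of a (Z)-3-aryl-3-(3,5-dialkoxyphenoxy)acrylic acid. This is not the chalcone oxidation or diketone dehydration that closes the ring at O1–C2.

## Logic of the disconnections

**20 ⇒ 18 (through 19).** No skeletal bond is cut; the O3'–CH2Ph bond is restored and the three acidic protons become ammonium counter-ions. A benzyl ether is chosen because it can be removed from a polysulfate under neutral, non-hydrolytic conditions. The gain is that O3', the one hydroxyl that reactivity cannot distinguish, stays covered during sulfation. The forward step must cleave one C–O bond by hydrogenolysis without touching three S–O bonds or C2=C3, and the proton exchange must be cold and brief.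

**18 ⇒ 17.** The three O–S bonds at O3, O7 and O4' are cut. In 17 the only other free hydroxyl is the chelated O5, so excess reagent can be used and selectivity rests on the substrate. The forward step must fully sulfate the hydrogen-bonded O3 while leaving O5 alone.

**17 ⇒ 16.** The O5–, O7– and O4'–allyl bonds are cut. Allyl ethers are orthogonal to the single benzyl ether, so one operation frees every oxygen except O3'. The forward step needs allyl transfer that leaves the benzyl ether and the oxidisable flavonol intact.

**16 ⇒ 13.** The C3–O bond is cut. C3–H is the only acidic vinylic C–H of the flavone, and the new hydroxyl appears at a position no protecting group ever occupied. The forward step needs C3 metalation and oxidation that tolerate allyl ethers.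

**13 ⇒ 11 (key disconnection, through 12).** The C4–C4a bond is cut, opening ring C to an acyclic acid in which ring A is only an aryl ether. This removes the need for any C-acylated, unsymmetrically substituted ring A building block. The forward step needs an acyl electrophile mild enough for allyl and benzyl ethers, and a cis relation between aryloxy and carboxyl groups, or their equilibration.

**11 ⇒ 9 ⇒ 6 + 8 (through 10).** After ester hydrolysis, the O1–C2 enol ether bond is cut. This is the convergent cut: 6 carries ring B and C2, C3, C4; 8 carries ring A. The forward step needs O-selective rather than C-selective conjugate addition, which basic conditions provide.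

**6 ⇒ 4 ⇒ 3.** The bond between the alkyne and the ester carbon is cut, then the alkyne is traced to the aldehyde carbon plus one carbon. The forward steps are a dibromo-olefination and an elimination/acylation sequence that tolerate both ethers.

**3 ⇒ 2 ⇒ 1.** The O3–benzyl bond, then the O4–allyl bond, are cut. The order follows acidity: the hydroxyl para to the formyl group reacts first, which places allyl on the future O4' and benzyl on the future O3'.

**8 ⇒ 7.** Two O–allyl bonds are cut. Because 7 is threefold symmetric, any two oxygens give the same product; the forward step only has to stop at the bis-ether.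

## Other disconnections considered

Alternative 1: the first plan to come to mind (Algar–Flynn–Oyamada) cuts O1–C2 together with the C3–O bond.
- Forward: aldol condensation of 3 with 1-[2-hydroxy-4,6-bis(allyloxy)phenyl]ethan-1-one A1 would give the chalcone A2; alkaline hydrogen peroxide would then be expected to give 16.
- Ground for preferring the chosen plan: in A2 the carbonyl is flanked by two ortho oxygen substituents, which twists the enone. The phenoxide can then close 6-endo at the β-carbon (flavonol) or 5-exo at the α-carbon (aurone skeleton), and the 5-exo mode is expected to compete most for exactly this substitution pattern. The C4–C4a closure has no such second mode.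
- A1 also needs a C-acylated, unsymmetrically protected ring A, whereas 8 is used as the symmetric phenol.

Alternative 2: an Allan–Robinson/Baker–Venkataraman plan cuts C2–C3 (acyl transfer), then O1–C2.
- Forward: 2-(allyloxy)-1-[2-hydroxy-4,6-bis(allyloxy)phenyl]ethan-1-one A3 would be O-acylated with 4-(allyloxy)-3-(benzyloxy)benzoyl chloride A4. A base-induced 1,3-acyl shift would give the diketone A5, and acid dehydration would give the 3-O-allyl flavone A6, which de-allylation would convert to 17.
- Merit: the C3 oxygen is carried in from the start.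
- Ground for preferring the chosen plan: A3 needs a Hoesch-type C-acylation of 7 with an alkoxyacetonitrile and then selective bis-allylation, and A4 needs oxidation and activation of 3, so the step count is not lower. The 2-alkoxy-1,3-diketone A5 is open to retro-Claisen cleavage by the base that forms it. Ring C is again closed at the heteroatom.

Alternative 3: a carbonylative annulation cuts C4–C4a and C3–C4, with carbon monoxide as C4.
- Forward: carbonylative Sonogashira coupling of 2-iodo-3,5-bis(allyloxy)phenol A7 with 1-(allyloxy)-2-(benzyloxy)-4-ethynylbenzene A8 under a palladium catalyst, then 6-endo-dig closure, would give 13.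
- Ground for preferring the chosen plan: A7 requires mono-iodination of 8 at C2, but C4 of 8 (between the two allyloxy groups) is at least as nucleophilic. This creates a regiochemical problem on the very ring that is symmetric in the chosen plan.
- The zerovalent palladium catalyst ionises aryl allyl ethers, so the allyl/benzyl pairing would have to be abandoned. The ynone intermediate can also close 5-exo.
- The chosen plan takes the same three carbons from 6 and needs neither a metal nor carbon monoxide.

Key step: step 8

Assumption: the target is drawn as the free tris(hydrogen sulfate); such acids hydrolyse under their own acidity, so the free acid is generated only in the last operation by cold cation exchange and should be kept cold or returned to a salt for storage.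

## Steps

Step 1
Reactants: 1 3,4-dihydroxybenzaldehyde
Product: 2 4-(allyloxy)-3-hydroxybenzaldehyde
Conditions: allyl bromide (1.05 equiv), NaHCO3, DMF, 40 °C
Reagents that add atoms: allyl bromide, C=CCBr
Why: Williamson etherification under acidity control: the 4-OH is para to the formyl group and far more acidic than the 3-OH, so hydrogencarbonate should ionise and alkylate O4 only. This choice fixes the later distinction between O4' (sulfate) and O3' (free).

Step 2
Reactants: 2 4-(allyloxy)-3-hydroxybenzaldehyde
Product: 3 4-(allyloxy)-3-(benzyloxy)benzaldehyde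
Conditions: BnBr, K2CO3, DMF, rt
Reagents that add atoms: benzyl bromide, BrCc1ccccc1
Why: Williamson etherification of the one remaining phenol; the benzyl group placed here is the only one in the route and stays until the last step.

Step 3
Reactants: 3 4-(allyloxy)-3-(benzyloxy)benzaldehyde
Product: 4 1-(allyloxy)-2-(benzyloxy)-4-(2,2-dibromovinyl)benzene
Conditions: CBr4, PPh3, CH2Cl2, 0 °C
Reagents that add atoms: carbon tetrabromide, BrC(Br)(Br)Br
Why: First stage of the Corey–Fuchs reaction, a Wittig olefination by the dibromomethylene ylide made in the flask; the isolated allyl double bond and both ethers are inert to it.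

Step 4
Reactants: 4 1-(allyloxy)-2-(benzyloxy)-4-(2,2-dibromovinyl)benzene
Product: 6 methyl 3-[4-(allyloxy)-3-(benzyloxy)phenyl]prop-2-ynoate, via lithium acetylide 5 (not isolated)
Conditions: n-BuLi (2.1 equiv), THF, −78 °C; then ClCO2Me, −78 °C to rt
Reagents that add atoms: methyl chloroformate, COC(=O)Cl
Why: Second stage of the Corey–Fuchs reaction: bromine–lithium exchange, α-elimination with 1,2-shift and deprotonation give the lithium acetylide, which is C-acylated by the chloroformate. At −78 °C the aryl allyl and benzyl ethers are not metalated.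

Step 5
Reactants: 7 benzene-1,3,5-triol (phloroglucinol)
Product: 8 3,5-bis(allyloxy)phenol
Conditions: allyl bromide (2.0 equiv), K2CO3, DMF, rt
Reagents that add atoms: allyl bromide, C=CCBr
Why: Williamson etherification of a threefold-symmetric triol, so every bis-ether is the same compound; the bis-ether is expected as the main part of a statistical mixture and is separated from mono- and tris-ether by chromatography. Carbonate in a dipolar aprotic solvent favours O- over C-allylation.

Step 6
Reactants: 6 methyl 3-[4-(allyloxy)-3-(benzyloxy)phenyl]prop-2-ynoate; 8 3,5-bis(allyloxy)phenol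
Product: 9 methyl (Z)-3-[4-(allyloxy)-3-(benzyloxy)phenyl]-3-[3,5-bis(allyloxy)phenoxy]prop-2-enoate
Conditions: K2CO3 (0.5 equiv), DMF, 90 °C
Reagents that add atoms: none
Why: Base-mediated oxa-Michael addition of a phenoxide to an alkynoate; anti addition should favour the Z isomer (aryloxy cis to the ester), and any E isomer is carried along. Making O1–C2 under base fixes the flavone connectivity, whereas acid would join the same partners through carbon towards a 4-arylcoumarin.

Step 7
Reactants: 9 methyl (Z)-3-[4-(allyloxy)-3-(benzyloxy)phenyl]-3-[3,5-bis(allyloxy)phenoxy]prop-2-enoate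
Product: 11 (Z)-3-[4-(allyloxy)-3-(benzyloxy)phenyl]-3-[3,5-bis(allyloxy)phenoxy]prop-2-enoic acid, via lithium carboxylate 10 (not isolated)
Conditions: LiOH, THF/MeOH/H2O, rt; then 1 M HCl to pH 3–4, 0 °C
Reagents that add atoms: lithium hydroxide, [Li+].[OH-]
Why: Ester saponification; the β-carbon carries two donors (aryloxy and para-alkoxyaryl), so hydroxide should attack the ester carbonyl rather than displace the phenoxide by addition–elimination.

Step 8
Reactants: 11 (Z)-3-[4-(allyloxy)-3-(benzyloxy)phenyl]-3-[3,5-bis(allyloxy)phenoxy]prop-2-enoic acid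
Product: 13 5,7-bis(allyloxy)-2-[4-(allyloxy)-3-(benzyloxy)phenyl]-4H-chromen-4-one, via mixed trifluoroacetic anhydride 12 (not isolated)
Conditions: (CF3CO)2O (1.2 equiv), CH2Cl2, 0 °C to rt
Reagents that add atoms: none
Why: Ruhemann-type chromone closure, an intramolecular Friedel–Crafts acylation of a 3-aryloxyacrylic acid, run under the mild anhydride activation that closes 2-aryloxybenzoic acids to xanthones. Acid 11 and (CF3CO)2O give mixed anhydride 12 and one equivalent of CF3CO2H; the ortho carbon of the phenoxy ring, para to one allyloxy group and ortho to the other, attacks the activated acyl carbon in a 6-exo-trig closure that forms C4–C4a, and loss of trifluoroacetate and the arenium proton gives pyranone ring C. No stereocentre is formed. Site selectivity on ring A comes from symmetry: the two ortho carbons of the 3,5-bis(allyloxy)phenoxy group are equivalent, and the third activated carbon, between the two allyloxy groups, cannot reach the acyl carbon. Ring A should win over ring B because it is a 1,3,5-trioxygenated arene closing a six-membered ring, whereas attack by ring B would have to form a strained indenone from the E isomer. Only the Z isomer can cyclise, but protonation at the α-carbon by CF3CO2H gives a cation stabilised by both the aryloxy oxygen and the para-allyloxyphenyl group, so any E isomer should equilibrate and drain through the irreversible acylation. Flavone rather than 4-arylcoumarin connectivity was already fixed in step 6, where O1–C2 was made first. Allyl and benzyl ethers should tolerate the anhydride and the weak acid at this temperature.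

Step 9
Reactants: 13 5,7-bis(allyloxy)-2-[4-(allyloxy)-3-(benzyloxy)phenyl]-4H-chromen-4-one
Product: 16 5,7-bis(allyloxy)-2-[4-(allyloxy)-3-(benzyloxy)phenyl]-3-hydroxy-4H-chromen-4-one, via 3-lithioflavone 14 (not isolated), via lithium trimethoxyborate 15 (not isolated)
Conditions: LiN(iPr)2, THF, −78 °C; B(OMe)3, −78 to 0 °C; then AcOH, 30% H2O2, 0 °C to rt
Reagents that add atoms: hydrogen peroxide, OO
Why: C3 lithiation of a flavone by a hindered amide base (C3–H, α to the carbonyl, is the only acidic vinylic C–H), borylation, and oxidative 1,2-shift from boron to oxygen. The sequence uses no electrophilic oxidant, so the three allyl double bonds should survive, and the weakly acidic peroxide work-up avoids alkaline degradation of the flavonol.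

Step 10
Reactants: 16 5,7-bis(allyloxy)-2-[4-(allyloxy)-3-(benzyloxy)phenyl]-3-hydroxy-4H-chromen-4-one
Product: 17 2-[3-(benzyloxy)-4-hydroxyphenyl]-3,5,7-trihydroxy-4H-chromen-4-one (3'-O-benzylquercetin)
Conditions: Pd(PPh3)4 (5 mol %), morpholine, THF, rt, argon
Reagents that add atoms: none
Why: Tsuji–Trost de-allylation: zerovalent palladium ionises each aryl allyl ether to a π-allyl complex and a phenoxide, and morpholine traps the allyl group irreversibly. The benzyl ether cannot ionise this way, so O3' stays covered; argon protects the electron-rich flavonol from air oxidation.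

Step 11
Reactants: 17 2-[3-(benzyloxy)-4-hydroxyphenyl]-3,5,7-trihydroxy-4H-chromen-4-one (3'-O-benzylquercetin)
Product: 18 tris(triethylammonium) 2-[3-(benzyloxy)-4-(sulfonatooxy)phenyl]-5-hydroxy-4-oxo-4H-chromene-3,7-diyl bis(sulfate)
Conditions: SO3·NEt3 (6 equiv), DMF, 40 °C
Reagents that add atoms: sulfur trioxide–triethylamine complex, CC[N+](CC)(CC)S(=O)(=O)[O-]
Why: O-sulfonation of phenols by an amine–sulfur trioxide complex, with the amine becoming the counter-ion. O7, O4' and the enolic O3 should react, O5 is held in a six-membered hydrogen bond to the carbonyl and is the least nucleophilic hydroxyl, and O3' is blocked, so regiochemistry does not depend on reagent control.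

Step 12
Reactants: 18 tris(triethylammonium) 2-[3-(benzyloxy)-4-(sulfonatooxy)phenyl]-5-hydroxy-4-oxo-4H-chromene-3,7-diyl bis(sulfate)
Product: 20 quercetin 3,4',7-tris(hydrogen sulfate), via triethylammonium salt 19 (not isolated)
Conditions: H2 (1 atm), 10% Pd/C, MeOH/H2O, rt; then Dowex 50WX8 (H+ form), H2O, 0 °C, freeze-drying
Reagents that add atoms: none
Why: Hydrogenolysis of the benzyl ether over palladium on carbon; sulfate monoester anions are not reduced and do not poison the catalyst, and the flavonol C2=C3 bond is part of a vinylogous ester and should not be hydrogenated at 1 atm. Cold passage through a sulfonic acid resin exchanges triethylammonium for protons.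

## Compound list

1 | 3,4-dihydroxybenzaldehyde | O=Cc1ccc(O)c(O)c1 | starting material
2 | 4-(allyloxy)-3-hydroxybenzaldehyde | O=Cc1ccc(OCC=C)c(O)c1 | intermediate
3 | 4-(allyloxy)-3-(benzyloxy)benzaldehyde | O=Cc1ccc(OCC=C)c(OCc2ccccc2)c1 | intermediate
4 | 1-(allyloxy)-2-(benzyloxy)-4-(2,2-dibromovinyl)benzene | BrC(Br)=Cc1ccc(OCC=C)c(OCc2ccccc2)c1 | intermediate
5 | lithium [4-(allyloxy)-3-(benzyloxy)phenyl]acetylide (not isolated) | [Li]C#Cc1ccc(OCC=C)c(OCc2ccccc2)c1 | intermediate
6 | methyl 3-[4-(allyloxy)-3-(benzyloxy)phenyl]prop-2-ynoate | COC(=O)C#Cc1ccc(OCC=C)c(OCc2ccccc2)c1 | intermediate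
7 | benzene-1,3,5-triol (phloroglucinol) | Oc1cc(O)cc(O)c1 | starting material
8 | 3,5-bis(allyloxy)phenol | Oc1cc(OCC=C)cc(OCC=C)c1 | intermediate
9 | methyl (Z)-3-[4-(allyloxy)-3-(benzyloxy)phenyl]-3-[3,5-bis(allyloxy)phenoxy]prop-2-enoate (any E isomer is carried along) | COC(=O)/C=C(\Oc1cc(OCC=C)cc(OCC=C)c1)c1ccc(OCC=C)c(OCc2ccccc2)c1 | intermediate
10 | lithium (Z)-3-[4-(allyloxy)-3-(benzyloxy)phenyl]-3-[3,5-bis(allyloxy)phenoxy]prop-2-enoate (not isolated) | [Li+].[O-]C(=O)/C=C(\Oc1cc(OCC=C)cc(OCC=C)c1)c1ccc(OCC=C)c(OCc2ccccc2)c1 | intermediate
11 | (Z)-3-[4-(allyloxy)-3-(benzyloxy)phenyl]-3-[3,5-bis(allyloxy)phenoxy]prop-2-enoic acid | OC(=O)/C=C(\Oc1cc(OCC=C)cc(OCC=C)c1)c1ccc(OCC=C)c(OCc2ccccc2)c1 | intermediate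
12 | (Z)-3-[4-(allyloxy)-3-(benzyloxy)phenyl]-3-[3,5-bis(allyloxy)phenoxy]prop-2-enoic trifluoroacetic anhydride (not isolated) | O=C(OC(=O)C(F)(F)F)/C=C(\Oc1cc(OCC=C)cc(OCC=C)c1)c1ccc(OCC=C)c(OCc2ccccc2)c1 | intermediate
13 | 5,7-bis(allyloxy)-2-[4-(allyloxy)-3-(benzyloxy)phenyl]-4H-chromen-4-one | O=c1cc(-c2ccc(OCC=C)c(OCc3ccccc3)c2)oc2cc(OCC=C)cc(OCC=C)c12 | intermediate
14 | {5,7-bis(allyloxy)-2-[4-(allyloxy)-3-(benzyloxy)phenyl]-4-oxo-4H-chromen-3-yl}lithium (not isolated) | [Li]c1c(-c2ccc(OCC=C)c(OCc3ccccc3)c2)oc2cc(OCC=C)cc(OCC=C)c2c1=O | intermediate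
15 | lithium {5,7-bis(allyloxy)-2-[4-(allyloxy)-3-(benzyloxy)phenyl]-4-oxo-4H-chromen-3-yl}trimethoxyborate (not isolated) | [Li+].CO[B-](OC)(OC)c1c(-c2ccc(OCC=C)c(OCc3ccccc3)c2)oc2cc(OCC=C)cc(OCC=C)c2c1=O | intermediate
16 | 5,7-bis(allyloxy)-2-[4-(allyloxy)-3-(benzyloxy)phenyl]-3-hydroxy-4H-chromen-4-one | O=c1c(O)c(-c2ccc(OCC=C)c(OCc3ccccc3)c2)oc2cc(OCC=C)cc(OCC=C)c12 | intermediate
17 | 2-[3-(benzyloxy)-4-hydroxyphenyl]-3,5,7-trihydroxy-4H-chromen-4-one (3'-O-benzylquercetin) | O=c1c(O)c(-c2ccc(O)c(OCc3ccccc3)c2)oc2cc(O)cc(O)c12 | intermediate
18 | tris(triethylammonium) 2-[3-(benzyloxy)-4-(sulfonatooxy)phenyl]-5-hydroxy-4-oxo-4H-chromene-3,7-diyl bis(sulfate) | O=c1c(OS(=O)(=O)[O-])c(-c2ccc(OS(=O)(=O)[O-])c(OCc3ccccc3)c2)oc2cc(OS(=O)(=O)[O-])cc(O)c12.CC[NH+](CC)CC.CC[NH+](CC)CC.CC[NH+](CC)CC | intermediate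
19 | tris(triethylammonium) 5-hydroxy-2-[3-hydroxy-4-(sulfonatooxy)phenyl]-4-oxo-4H-chromene-3,7-diyl bis(sulfate) (not isolated) | O=c1c(OS(=O)(=O)[O-])c(-c2ccc(OS(=O)(=O)[O-])c(O)c2)oc2cc(OS(=O)(=O)[O-])cc(O)c12.CC[NH+](CC)CC.CC[NH+](CC)CC.CC[NH+](CC)CC | intermediate
20 | quercetin 3,4',7-tris(hydrogen sulfate) | O=c1c(OS(=O)(=O)O)c(-c2ccc(OS(=O)(=O)O)c(O)c2)oc2cc(OS(=O)(=O)O)cc(O)c12 | target

## Step count and least certain steps

Total step count: 12. Longest linear sequence: 11 steps (steps 1–4 and 6–12); step 5 is the side branch to 8.

**Step 8 (key step).**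
- Most likely failure: incomplete equilibration of the E to the Z enol ether under the weak acid, so that part of the material never reaches the cyclisation geometry.
- Also possible: trifluoroacetylation of the free, doubly activated ring A carbon by the anhydride, or acid-promoted hydrolysis of the enol ether C–O bond if moisture is present.
- Fallback, which closes ring C at the heteroatom instead, sets out from 4 and comes back at 13. Commercial 2,4,6-trihydroxybenzaldehyde F1 is bis-allylated at its two non-chelated hydroxyls (allyl bromide, K2CO3) to 2-hydroxy-4,6-bis(allyloxy)benzaldehyde F2. Its sodium phenoxide (NaH) is treated with the acetylide 5, generated from 4 as in step 4, to give 1-[2-hydroxy-4,6-bis(allyloxy)phenyl]-3-[4-(allyloxy)-3-(benzyloxy)phenyl]prop-2-yn-1-ol F3. MnO2 oxidises this to 1-[2-hydroxy-4,6-bis(allyloxy)phenyl]-3-[4-(allyloxy)-3-(benzyloxy)phenyl]prop-2-yn-1-one F4. Diethylamine in ethanol then adds to the ynone, and 6-endo attack of the phenol on the enaminone with loss of the amine gives 13.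

**Step 6.**
- Most likely failure: attack through carbon by the ambident, electron-rich phenoxide followed by lactonisation, or slow addition because the para-alkoxyaryl group lowers the electrophilicity of the β-carbon; prolonged heating then erodes the material.
- Fallback sets out from 6 and comes back at 9. Anti-hydrobromination of 6 with LiBr in acetic acid gives methyl (Z)-3-bromo-3-[4-(allyloxy)-3-(benzyloxy)phenyl]prop-2-enoate F5. An Ullmann-type vinyl etherification with 8 (CuI, 1,10-phenanthroline, Cs2CO3, toluene) then makes O1–C2 with retention of geometry to give 9.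

**Step 9.**
- Most likely failure: addition of the amide base to the pyranone instead of C3 deprotonation, competing deprotonation at an allylic O–CH2, or slow oxidation of the allyl double bonds or the flavonol during the peroxide work-up.
- Fallback, which replaces metalation by electrophilic epoxidation of C2=C3 after the alkenes are gone, sets out from 13 and comes back at 17. De-allylation as in step 10 gives 2-[3-(benzyloxy)-4-hydroxyphenyl]-5,7-dihydroxy-4H-chromen-4-one F6. NaH and chloromethyl methyl ether give 2-[3-(benzyloxy)-4-(methoxymethoxy)phenyl]-5,7-bis(methoxymethoxy)-4H-chromen-4-one F7. Dimethyldioxirane followed by a trace of p-toluenesulfonic acid gives 2-[3-(benzyloxy)-4-(methoxymethoxy)phenyl]-3-hydroxy-5,7-bis(methoxymethoxy)-4H-chromen-4-one F8. Methanolic HCl removes the three methoxymethyl groups to give 17.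

**Step 11.**
- Most likely failure: incomplete sulfation of the hydrogen-bonded, hindered O3, or partial over-sulfation at O5 under the excess needed to finish O3. Either leaves a mixture of polyanions that is hard to separate.
- Fallback, which carries the sulfates as neutral diesters that can be purified on silica, sets out from 17 and comes back at 20. 2,2,2-Trichloroethyl chlorosulfate with NEt3 and 4-(dimethylamino)pyridine gives 2-[3-(benzyloxy)-4-{[(2,2,2-trichloroethoxy)sulfonyl]oxy}phenyl]-5-hydroxy-4-oxo-4H-chromene-3,7-diyl bis(2,2,2-trichloroethyl) bis(sulfate) F9. Transfer hydrogenolysis (10% Pd/C, ammonium formate, MeOH) removes the three trichloroethyl groups and the benzyl group together, and cold cation exchange gives 20.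

**Step 12.**
- Most likely failure: slow hydrogenolysis of a benzyl ether flanked by an ortho sulfate on a strongly adsorbed polyanion, with sulfate loss during the long exposure and during acidification.
- Fallback, which removes the benzyl group before any sulfate is present, sets out from 17 and comes back at 20. Hydrogenolysis (H2, 10% Pd/C) gives 3,3',4',5,7-pentahydroxyflavone (quercetin) F10. Sulfation with dicyclohexylcarbodiimide and tetrabutylammonium hydrogen sulfate in pyridine transfers sulfate in the order of phenol acidity (O7 and O4', then O3, with O3' and O5 last). It is stopped at the trisulfate stage, and cation exchange gives 20. This version relies on reagent control for O3' versus O4'.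

**Step 5.**
- Most likely failure: the statistical spread over mono-, bis- and tris-ethers, together with C-allylation of the very electron-rich ring, makes isolation of 8 inefficient.
- Fallback replaces 7 as the starting point and comes back at 8. Commercial 5-bromobenzene-1,3-diol F11 is exhaustively allylated to 1,3-bis(allyloxy)-5-bromobenzene F12. Bromine–lithium exchange (n-BuLi, THF, −78 °C), B(OMe)3 and H2O2 oxidation turn the C–Br bond into C–OH to give 8.

## Further compounds

F1 | step 8 | 2,4,6-trihydroxybenzaldehyde (commercial) | O=Cc1c(O)cc(O)cc1O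
F2 | step 8 | 2-hydroxy-4,6-bis(allyloxy)benzaldehyde | O=Cc1c(O)cc(OCC=C)cc1OCC=C
F3 | step 8 | 1-[2-hydroxy-4,6-bis(allyloxy)phenyl]-3-[4-(allyloxy)-3-(benzyloxy)phenyl]prop-2-yn-1-ol (racemic) | OC(C#Cc1ccc(OCC=C)c(OCc2ccccc2)c1)c1c(O)cc(OCC=C)cc1OCC=C
F4 | step 8 | 1-[2-hydroxy-4,6-bis(allyloxy)phenyl]-3-[4-(allyloxy)-3-(benzyloxy)phenyl]prop-2-yn-1-one | O=C(C#Cc1ccc(OCC=C)c(OCc2ccccc2)c1)c1c(O)cc(OCC=C)cc1OCC=C
F5 | step 6 | methyl (Z)-3-bromo-3-[4-(allyloxy)-3-(benzyloxy)phenyl]prop-2-enoate | COC(=O)/C=C(\Br)c1ccc(OCC=C)c(OCc2ccccc2)c1
F6 | step 9 | 2-[3-(benzyloxy)-4-hydroxyphenyl]-5,7-dihydroxy-4H-chromen-4-one | O=c1cc(-c2ccc(O)c(OCc3ccccc3)c2)oc2cc(O)cc(O)c12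
F7 | step 9 | 2-[3-(benzyloxy)-4-(methoxymethoxy)phenyl]-5,7-bis(methoxymethoxy)-4H-chromen-4-one | O=c1cc(-c2ccc(OCOC)c(OCc3ccccc3)c2)oc2cc(OCOC)cc(OCOC)c12
F8 | step 9 | 2-[3-(benzyloxy)-4-(methoxymethoxy)phenyl]-3-hydroxy-5,7-bis(methoxymethoxy)-4H-chromen-4-one | O=c1c(O)c(-c2ccc(OCOC)c(OCc3ccccc3)c2)oc2cc(OCOC)cc(OCOC)c12
F9 | step 11 | 2-[3-(benzyloxy)-4-{[(2,2,2-trichloroethoxy)sulfonyl]oxy}phenyl]-5-hydroxy-4-oxo-4H-chromene-3,7-diyl bis(2,2,2-trichloroethyl) bis(sulfate) | O=c1c(OS(=O)(=O)OCC(Cl)(Cl)Cl)c(-c2ccc(OS(=O)(=O)OCC(Cl)(Cl)Cl)c(OCc3ccccc3)c2)oc2cc(OS(=O)(=O)OCC(Cl)(Cl)Cl)cc(O)c12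
F10 | step 12 | 3,3',4',5,7-pentahydroxyflavone (quercetin) | O=c1c(O)c(-c2ccc(O)c(O)c2)oc2cc(O)cc(O)c12
F11 | step 5 | 5-bromobenzene-1,3-diol (commercial) | Oc1cc(O)cc(Br)c1
F12 | step 5 | 1,3-bis(allyloxy)-5-bromobenzene | Brc1cc(OCC=C)cc(OCC=C)c1
A1 | alternative 1 | 1-[2-hydroxy-4,6-bis(allyloxy)phenyl]ethan-1-one | CC(=O)c1c(O)cc(OCC=C)cc1OCC=C
A2 | alternative 1 | (E)-1-[2-hydroxy-4,6-bis(allyloxy)phenyl]-3-[4-(allyloxy)-3-(benzyloxy)phenyl]prop-2-en-1-one | O=C(/C=C/c1ccc(OCC=C)c(OCc2ccccc2)c1)c1c(O)cc(OCC=C)cc1OCC=C
A3 | alternative 2 | 2-(allyloxy)-1-[2-hydroxy-4,6-bis(allyloxy)phenyl]ethan-1-one | C=CCOCC(=O)c1c(O)cc(OCC=C)cc1OCC=C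
A4 | alternative 2 | 4-(allyloxy)-3-(benzyloxy)benzoyl chloride | O=C(Cl)c1ccc(OCC=C)c(OCc2ccccc2)c1
A5 | alternative 2 | 2-(allyloxy)-1-[2-hydroxy-4,6-bis(allyloxy)phenyl]-3-[4-(allyloxy)-3-(benzyloxy)phenyl]propane-1,3-dione (racemic) | C=CCOC(C(=O)c1ccc(OCC=C)c(OCc2ccccc2)c1)C(=O)c1c(O)cc(OCC=C)cc1OCC=C
A6 | alternative 2 | 3,5,7-tris(allyloxy)-2-[4-(allyloxy)-3-(benzyloxy)phenyl]-4H-chromen-4-one | O=c1c(OCC=C)c(-c2ccc(OCC=C)c(OCc3ccccc3)c2)oc2cc(OCC=C)cc(OCC=C)c12
A7 | alternative 3 | 2-iodo-3,5-bis(allyloxy)phenol | Oc1cc(OCC=C)cc(OCC=C)c1I
A8 | alternative 3 | 1-(allyloxy)-2-(benzyloxy)-4-ethynylbenzene | C#Cc1ccc(OCC=C)c(OCc2ccccc2)c1
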